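**Retrosynthetic overview**
1. Target ⇐ debenzylation, desilylation and C‑8′ epimerisation (cis → all‑trans aroyl oxolane) of a protected precursor whose 7′‑ketone is masked as a 1,3‑dithiane.
2. The erythro arylglycerol β‑aryl ether ⇐ Evans syn‑aldol of aryloxyacetyl imide 20 with O‑benzylvanillin, reductive auxiliary removal, then Mitsunobu inversion at C‑7″ (threo → erythro).
3. Imide 20 ⇐ phenol 14 by O‑alkylation with bromoacetate; 14 ⇐ tetraol 13 by quinone‑methide cyclisation. This is the only ring made, and it is closed before the side chain is attached.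
4. Tetraol 13 ⇐ lactone 12 (LiAlH4) ⇐ three‑component Michael/aldol coupling of lithiated dithiane 8, (5R)‑menthyloxybutenolide 5 and aldehyde 9 (forms C‑8′–C‑7′ and C‑8–C‑7).
5. Building blocks: furfural, (−)‑menthol, syringaldehyde, O‑benzylvanillin, (R)‑4‑benzyl‑2‑oxazolidinone.

Assumption: lignan numbering is used in the descriptions (C‑7/8/9 = central syringyl unit and oxolane, primes = aroyl unit, double primes = guaiacylglycerol unit). The carbinol centre formed in step 6 is carried as an epimer mixture because step 8 re‑sets it.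

**Route**

Step 1
Reactants: 1 furfural
Product: 3 5‑hydroxy‑2(5H)‑furanone (racemic), via furfural endoperoxide 2 (not isolated)
Conditions: O2, rose bengal (cat.), hν (visible), MeOH, rt
Reagents that add atoms: oxygen, O=O
Why: Dye‑sensitised singlet‑oxygen [4+2] cycloaddition to the furan gives the endoperoxide, which fragments in methanol with loss of the formyl carbon as methyl formate; no stereocentre is controlled.

Step 2
Reactants: 3 5‑hydroxy‑2(5H)‑furanone; 4 (−)‑menthol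
Product: 5 (5R)‑5‑[(1R,2S,5R)‑menthyloxy]‑2(5H)‑furanone
Conditions: CSA (cat.), toluene, reflux (Dean–Stark); crystallise from petroleum ether, acid‑equilibrate and recrystallise the mother liquor
Reagents that add atoms: none
Why: Acid‑catalysed acetalisation gives both C‑5 epimers, which interconvert under acid, so the less soluble (5R)‑diastereomer is collected by crystallisation (auxiliary‑based resolution).

Step 3
Reactants: 6 syringaldehyde
Product: 7 4‑benzyloxy‑3,5‑dimethoxybenzaldehyde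
Conditions: BnBr, K2CO3, DMF, 60 °C
Reagents that add atoms: benzyl bromide, BrCc1ccccc1
Why: Williamson etherification of the acidic phenol installs a benzyl group that survives every later step until the final hydrogenolysis.

Step 4
Reactants: 7 4‑benzyloxy‑3,5‑dimethoxybenzaldehyde
Product: 8 2‑(4‑benzyloxy‑3,5‑dimethoxyphenyl)‑1,3‑dithiane
Conditions: HS(CH2)3SH, BF3·OEt2 (cat.), CH2Cl2, 0 °C → rt
Reagents that add atoms: propane‑1,3‑dithiol, SCCCS
Why: Lewis‑acid thioacetalisation converts the aldehyde into an acyl‑anion equivalent (umpolung) that also masks the future 7′‑ketone.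

Step 5
Reactants: 6 syringaldehyde
Product: 9 4‑formyl‑2,6‑dimethoxyphenyl pivalate
Conditions: PivCl, Et3N, DMAP (cat.), CH2Cl2, 0 °C → rt
Reagents that add atoms: pivaloyl chloride, CC(C)(C)C(Cl)=O
Why: O‑acylation gives a hindered ester that tolerates a lithium enolate at −78 °C and is removed by the hydride reduction in step 7.

Step 6
Reactants: 8 2‑(4‑benzyloxy‑3,5‑dimethoxyphenyl)‑1,3‑dithiane; 5 (5R)‑menthyloxybutenolide; 9 4‑formyl‑2,6‑dimethoxyphenyl pivalate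
Product: 12 tandem Michael–aldol lactone (3S,4R,5R; both C‑7 carbinol epimers), via 2‑lithio‑1,3‑dithiane 10 (not isolated), via lithium lactone enolate 11 (not isolated)
Conditions: n‑BuLi, THF, −78 → −30 °C; 5, −78 °C; then 9, −78 °C; sat. aq NH4Cl
Reagents that add atoms: none
Why: In this tandem conjugate addition–aldol reaction the lithiated dithiane adds 1,4 to the butenolide anti to the menthyloxy group (C‑4 = R) and the lactone enolate is trapped by aldehyde 9 anti to the new C‑4 substituent, which sets C‑8 (lactone C‑3 = S).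

Step 7
Reactants: 12 tandem Michael–aldol lactone
Product: 13 (2R,3R)‑2‑[hydroxy(4‑hydroxy‑3,5‑dimethoxyphenyl)methyl]‑3‑[2‑(4‑benzyloxy‑3,5‑dimethoxyphenyl)‑1,3‑dithian‑2‑yl]butane‑1,4‑diol (both carbinol epimers)
Conditions: LiAlH4 (excess), THF, 0 °C → reflux; Rochelle salt work‑up
Reagents that add atoms: none
Why: LiAlH4 reduces the lactone carbonyl to C‑9 H2OH, collapses the menthyl pseudo‑ester through the aldehyde to C‑9′ H2OH and cleaves the aryl pivalate, without touching the C‑8/C‑8′ centres.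

Step 8
Reactants: 13 tetraol
Product: 14 4‑[(2S,3R,4R)‑4‑[2‑(4‑benzyloxy‑3,5‑dimethoxyphenyl)‑1,3‑dithian‑2‑yl]‑3‑(hydroxymethyl)oxolan‑2‑yl]‑2,6‑dimethoxyphenol
Conditions: CSA (10 mol%), CH2Cl2/THF, 0 °C → rt
Reagents that add atoms: none
Why: The p‑hydroxybenzylic alcohol ionises through its quinone methide and the C‑9′ hydroxyl closes the oxolane (acid‑catalysed SN1 cycloetherification), so both carbinol epimers converge on the 2,3‑trans ring with C‑7 = S.

Step 9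
Reactants: 14 oxolane phenol
Product: 15 methyl 2‑{4‑[(2S,3R,4R)‑4‑(2‑aryl‑1,3‑dithian‑2‑yl)‑3‑(hydroxymethyl)oxolan‑2‑yl]‑2,6‑dimethoxyphenoxy}acetate
Conditions: BrCH2CO2Me, K2CO3, acetone, reflux
Reagents that add atoms: methyl bromoacetate, COC(=O)CBr
Why: Williamson alkylation occurs only at the phenoxide because the primary alcohol is not deprotonated by carbonate.

Step 10
Reactants: 15 aryloxyacetate
Product: 16 the C‑9 O‑TBS ether of 15
Conditions: TBSCl, imidazole, DMF, rt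
Reagents that add atoms: tert‑butyldimethylsilyl chloride, CC(C)(C)[Si](C)(C)Cl
Why: Silylation protects the primary alcohol against the acylation and boron‑enolate chemistry that follow.

Step 11
Reactants: 16 silylated ester
Product: 17 the corresponding aryloxyacetic acid
Conditions: LiOH, THF/MeOH/H2O, rt; then 0.5 M HCl to pH 4, 0 °C
Reagents that add atoms: lithium hydroxide, [Li+].[OH-]
Why: Saponification of the unhindered methyl ester leaves the primary TBS ether, dithiane and benzyl ether intact.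

Step 12
Reactants: 17 aryloxyacetic acid; 18 (R)‑4‑benzyl‑2‑oxazolidinone
Product: 20 (4R)‑4‑benzyl‑3‑(aryloxyacetyl)oxazolidin‑2‑one, via mixed pivalic anhydride 19 (not isolated)
Conditions: PivCl, Et3N, THF, −20 °C; then 18, LiCl, −20 °C → rt
Reagents that add atoms: none
Why: In this mixed‑anhydride N‑acylation the LiCl‑activated oxazolidinone attacks the less hindered carbonyl of the anhydride.

Step 13
Reactants: 20 aryloxyacetyl imide; 21 4‑benzyloxy‑3‑methoxybenzaldehyde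
Product: 23 (4R)‑4‑benzyl‑3‑[(2R,3S)‑3‑(4‑benzyloxy‑3‑methoxyphenyl)‑3‑hydroxy‑2‑(aryloxy)propanoyl]oxazolidin‑2‑one, via Z‑boron enolate 22 (not isolated)
Conditions: Bu2BOTf, iPr2NEt, CH2Cl2, −78 → 0 °C; 21, −78 → 0 °C; pH 7 buffer/MeOH (non‑oxidative work‑up, spares the dithiane)
Reagents that add atoms: none
Why: In this Evans syn‑aldol the Z‑boron enolate reacts through a Zimmerman–Traxler chair on the face away from the auxiliary benzyl group, which sets C‑8″ (final S) and gives the syn (threo) C‑7″ carbinol.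

Step 14
Reactants: 23 syn‑aldol imide
Product: 24 (1S,2S)‑1‑(4‑benzyloxy‑3‑methoxyphenyl)‑2‑(aryloxy)propane‑1,3‑diol (threo)
Conditions: LiBH4, THF/MeOH, 0 °C
Reagents that add atoms: none
Why: Borohydride reductive cleavage of the imide carbonyl releases the auxiliary and gives the 1,3‑diol without affecting either new stereocentre.

Step 15
Reactants: 24 threo diol
Product: 25 the primary (C‑9″) mono‑TBS ether of 24
Conditions: TBSCl (1.1 equiv), imidazole, CH2Cl2, 0 °C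
Reagents that add atoms: tert‑butyldimethylsilyl chloride, CC(C)(C)[Si](C)(C)Cl
Why: Silylation is selective for the primary hydroxyl over the hindered secondary benzylic one.

Step 16
Reactants: 25 mono‑TBS threo alcohol
Product: 26 (1R,2S) 4‑nitrobenzoate of the benzylic alcohol (erythro)
Conditions: 4‑O2NC6H4CO2H, PPh3, DIAD, toluene, 0 °C → rt
Reagents that add atoms: 4‑nitrobenzoic acid, OC(=O)c1ccc(cc1)[N+](=O)[O-]
Why: Mitsunobu esterification displaces the activated benzylic oxygen by SN2 with inversion, converting C‑7″ from S to R.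

Step 17
Reactants: 26 4‑nitrobenzoate
Product: 27 (1R,2S) erythro alcohol
Conditions: K2CO3 (cat.), MeOH/THF, 0 °C → rt
Reagents that add atoms: none
Why: Methanolysis of the activated aryl ester (transesterification) frees the inverted carbinol without touching the silyl ethers.

Step 18
Reactants: 27 erythro alcohol (dithiane)
Product: 28 (2S,3R,4R) 3,4‑cis aryl ketone
Conditions: Hg(ClO4)2·3H2O, CaCO3, THF/H2O, 0 °C
Reagents that add atoms: water, O
Why: Thiophilic Hg(II) opens the dithiane to an aryl‑stabilised thionium ion that is hydrolysed to the ketone, with CaCO3 buffering the acid to protect the benzylic alcohol and silyl ethers.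

Step 19
Reactants: 28 cis ketone
Product: 29 (2S,3R,4S) all‑trans aryl ketone
Conditions: DBU (cat.), CH2Cl2, rt
Reagents that add atoms: none
Why: Reversible enolisation of the aryl ketone lets C‑8′ settle trans to the neighbouring CH2OTBS group (thermodynamic epimerisation), which sets C‑8′ = S.

Step 20
Reactants: 29 all‑trans ketone
Product: 30 the dibenzyl ether of the target (three free aliphatic hydroxyls)
Conditions: HF·pyridine, pyridine, THF, 0 °C → rt
Reagents that add atoms: none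
Why: Buffered fluoride desilylation removes both primary TBS ethers without acid or base strong enough to disturb the benzylic alcohol or the ketone α‑centre.

Step 21
Reactants: 30 dibenzyl ether
Product: 31 CNP0236429.1 (target)
Conditions: H2 (1 atm), 10% Pd/C, EtOAc/MeOH, rt, stopped at full conversion
Reagents that add atoms: none
Why: Hydrogenolysis of the two aryl benzyl ethers is much faster than reduction of the aryl ketone or cleavage of the benzylic C–O bonds under neutral conditions.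

**Compound list**
(Ar′ = 4‑benzyloxy‑3,5‑dimethoxyphenyl; Men = (1R,2S,5R)‑menthyl)

1 | furfural | O=Cc1ccco1 | starting material
2 | furfural endoperoxide (1‑formyl‑2,3,7‑trioxabicyclo[2.2.1]hept‑5‑ene, racemic) | O=CC12C=CC(OO1)O2 | intermediate (not isolated)
3 | 5‑hydroxy‑2(5H)‑furanone (racemic) | O=C1C=CC(O)O1 | intermediate
4 | (−)‑menthol, (1R,2S,5R)‑2‑isopropyl‑5‑methylcyclohexanol | CC(C)[C@@H]1CC[C@@H](C)C[C@H]1O | starting material
5 | (5R)‑5‑[(1R,2S,5R)‑menthyloxy]‑2(5H)‑furanone | O=C1C=C[C@H](O[C@@H]2C[C@H](C)CC[C@H]2C(C)C)O1 | intermediate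
6 | syringaldehyde | COc1cc(C=O)cc(OC)c1O | starting material
7 | 4‑benzyloxy‑3,5‑dimethoxybenzaldehyde | COc1cc(C=O)cc(OC)c1OCc1ccccc1 | intermediate
8 | 2‑(4‑benzyloxy‑3,5‑dimethoxyphenyl)‑1,3‑dithiane | COc1cc(C2SCCCS2)cc(OC)c1OCc1ccccc1 | intermediate
9 | 4‑formyl‑2,6‑dimethoxyphenyl pivalate | COc1cc(C=O)cc(OC)c1OC(=O)C(C)(C)C | intermediate
10 | 2‑lithio‑2‑Ar′‑1,3‑dithiane | COc1cc(C2([Li])SCCCS2)cc(OC)c1OCc1ccccc1 | intermediate (not isolated)
11 | lithium enolate of (4R,5R)‑4‑(2‑Ar′‑1,3‑dithian‑2‑yl)‑5‑menthyloxy‑dihydrofuran‑2(3H)‑one | [Li]OC1=C[C@@H](C2(SCCCS2)c2cc(OC)c(OCc3ccccc3)c(OC)c2)[C@H](O[C@@H]2C[C@H](C)CC[C@H]2C(C)C)O1 | intermediate (not isolated)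
12 | (3S,4R,5R)‑4‑(2‑Ar′‑1,3‑dithian‑2‑yl)‑3‑[hydroxy(3,5‑dimethoxy‑4‑pivaloyloxyphenyl)methyl]‑5‑menthyloxy‑dihydrofuran‑2(3H)‑one, carbinol centre undefined (both epimers) | O=C1O[C@@H](O[C@@H]2C[C@H](C)CC[C@H]2C(C)C)[C@H](C2(SCCCS2)c2cc(OC)c(OCc3ccccc3)c(OC)c2)[C@H]1C(O)c1cc(OC)c(OC(=O)C(C)(C)C)c(OC)c1 | intermediate
13 | (2R,3R)‑2‑[hydroxy(4‑hydroxy‑3,5‑dimethoxyphenyl)methyl]‑3‑(2‑Ar′‑1,3‑dithian‑2‑yl)butane‑1,4‑diol, carbinol centre undefined (both epimers) | COc1cc(C(O)[C@@H](CO)[C@H](CO)C2(SCCCS2)c2cc(OC)c(OCc3ccccc3)c(OC)c2)cc(OC)c1O | intermediate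
14 | 4‑[(2S,3R,4R)‑4‑(2‑Ar′‑1,3‑dithian‑2‑yl)‑3‑(hydroxymethyl)oxolan‑2‑yl]‑2,6‑dimethoxyphenol | COc1cc([C@H]2OC[C@H](C3(SCCCS3)c3cc(OC)c(OCc4ccccc4)c(OC)c3)[C@@H]2CO)cc(OC)c1O | intermediate
15 | methyl 2‑{4‑[(2S,3R,4R)‑4‑(2‑Ar′‑1,3‑dithian‑2‑yl)‑3‑(hydroxymethyl)oxolan‑2‑yl]‑2,6‑dimethoxyphenoxy}acetate | COC(=O)COc1c(OC)cc(cc1OC)[C@H]1OC[C@H](C2(SCCCS2)c2cc(OC)c(OCc3ccccc3)c(OC)c2)[C@@H]1CO | intermediate
16 | C‑9 O‑TBS ether of 15 | COC(=O)COc1c(OC)cc(cc1OC)[C@H]1OC[C@H](C2(SCCCS2)c2cc(OC)c(OCc3ccccc3)c(OC)c2)[C@@H]1CO[Si](C)(C)C(C)(C)C | intermediate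
17 | 2‑{4‑[(2S,3R,4R)‑4‑(2‑Ar′‑1,3‑dithian‑2‑yl)‑3‑(TBSO‑methyl)oxolan‑2‑yl]‑2,6‑dimethoxyphenoxy}acetic acid | OC(=O)COc1c(OC)cc(cc1OC)[C@H]1OC[C@H](C2(SCCCS2)c2cc(OC)c(OCc3ccccc3)c(OC)c2)[C@@H]1CO[Si](C)(C)C(C)(C)C | intermediate
18 | (R)‑4‑benzyl‑2‑oxazolidinone | O=C1N[C@H](Cc2ccccc2)CO1 | starting material
19 | mixed pivalic anhydride of acid 17 | CC(C)(C)C(=O)OC(=O)COc1c(OC)cc(cc1OC)[C@H]1OC[C@H](C2(SCCCS2)c2cc(OC)c(OCc3ccccc3)c(OC)c2)[C@@H]1CO[Si](C)(C)C(C)(C)C | intermediate (not isolated)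
20 | (4R)‑4‑benzyl‑3‑(aryloxyacetyl)oxazolidin‑2‑one (aryloxy = the phenoxy unit of 17) | O=C(COc1c(OC)cc(cc1OC)[C@H]1OC[C@H](C2(SCCCS2)c2cc(OC)c(OCc3ccccc3)c(OC)c2)[C@@H]1CO[Si](C)(C)C(C)(C)C)N1C(=O)OC[C@H]1Cc1ccccc1 | intermediate
21 | 4‑benzyloxy‑3‑methoxybenzaldehyde (O‑benzylvanillin) | COc1cc(C=O)ccc1OCc1ccccc1 | starting material
22 | (Z)‑dibutylboron enolate of imide 20 (aryloxy cis to O–B) | CCCCB(CCCC)O/C(=C\Oc1c(OC)cc(cc1OC)[C@H]1OC[C@H](C2(SCCCS2)c2cc(OC)c(OCc3ccccc3)c(OC)c2)[C@@H]1CO[Si](C)(C)C(C)(C)C)N1C(=O)OC[C@H]1Cc1ccccc1 | intermediate (not isolated)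
23 | (4R)‑4‑benzyl‑3‑[(2R,3S)‑3‑(4‑benzyloxy‑3‑methoxyphenyl)‑3‑hydroxy‑2‑(aryloxy)propanoyl]oxazolidin‑2‑one (syn aldol) | O=C([C@H](Oc1c(OC)cc(cc1OC)[C@H]1OC[C@H](C2(SCCCS2)c2cc(OC)c(OCc3ccccc3)c(OC)c2)[C@@H]1CO[Si](C)(C)C(C)(C)C)[C@@H](O)c1ccc(OCc2ccccc2)c(OC)c1)N1C(=O)OC[C@H]1Cc1ccccc1 | intermediate
24 | (1S,2S)‑1‑(4‑benzyloxy‑3‑methoxyphenyl)‑2‑(aryloxy)propane‑1,3‑diol (threo) | OC[C@H](Oc1c(OC)cc(cc1OC)[C@H]1OC[C@H](C2(SCCCS2)c2cc(OC)c(OCc3ccccc3)c(OC)c2)[C@@H]1CO[Si](C)(C)C(C)(C)C)[C@@H](O)c1ccc(OCc2ccccc2)c(OC)c1 | intermediate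
25 | (1S,2S)‑1‑(4‑benzyloxy‑3‑methoxyphenyl)‑3‑(TBSO)‑2‑(aryloxy)propan‑1‑ol | CC(C)(C)[Si](C)(C)OC[C@H](Oc1c(OC)cc(cc1OC)[C@H]1OC[C@H](C2(SCCCS2)c2cc(OC)c(OCc3ccccc3)c(OC)c2)[C@@H]1CO[Si](C)(C)C(C)(C)C)[C@@H](O)c1ccc(OCc2ccccc2)c(OC)c1 | intermediate
26 | (1R,2S)‑1‑(4‑benzyloxy‑3‑methoxyphenyl)‑3‑(TBSO)‑2‑(aryloxy)propyl 4‑nitrobenzoate | CC(C)(C)[Si](C)(C)OC[C@H](Oc1c(OC)cc(cc1OC)[C@H]1OC[C@H](C2(SCCCS2)c2cc(OC)c(OCc3ccccc3)c(OC)c2)[C@@H]1CO[Si](C)(C)C(C)(C)C)[C@H](OC(=O)c1ccc(cc1)[N+](=O)[O-])c1ccc(OCc2ccccc2)c(OC)c1 | intermediate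
27 | (1R,2S)‑1‑(4‑benzyloxy‑3‑methoxyphenyl)‑3‑(TBSO)‑2‑(aryloxy)propan‑1‑ol (erythro) | CC(C)(C)[Si](C)(C)OC[C@H](Oc1c(OC)cc(cc1OC)[C@H]1OC[C@H](C2(SCCCS2)c2cc(OC)c(OCc3ccccc3)c(OC)c2)[C@@H]1CO[Si](C)(C)C(C)(C)C)[C@H](O)c1ccc(OCc2ccccc2)c(OC)c1 | intermediate
28 | (2S,3R,4R) cis ketone: oxolane with 4‑(4‑benzyloxy‑3,5‑dimethoxybenzoyl) cis to 3‑CH2OTBS, side chain as in 27 | CC(C)(C)[Si](C)(C)OC[C@H](Oc1c(OC)cc(cc1OC)[C@H]1OC[C@H](C(=O)c2cc(OC)c(OCc3ccccc3)c(OC)c2)[C@@H]1CO[Si](C)(C)C(C)(C)C)[C@H](O)c1ccc(OCc2ccccc2)c(OC)c1 | intermediate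
29 | (2S,3R,4S) all‑trans ketone (C‑8′ epimer of 28) | CC(C)(C)[Si](C)(C)OC[C@H](Oc1c(OC)cc(cc1OC)[C@H]1OC[C@@H](C(=O)c2cc(OC)c(OCc3ccccc3)c(OC)c2)[C@@H]1CO[Si](C)(C)C(C)(C)C)[C@H](O)c1ccc(OCc2ccccc2)c(OC)c1 | intermediate
30 | 4,4″‑di‑O‑benzyl ether of the target | OC[C@H](Oc1c(OC)cc(cc1OC)[C@H]1OC[C@@H](C(=O)c2cc(OC)c(OCc3ccccc3)c(OC)c2)[C@@H]1CO)[C@H](O)c1ccc(OCc2ccccc2)c(OC)c1 | intermediate
31 | CNP0236429.1, (7S,8R,8′S,7″R,8″S) | COc1cc([C@@H](O)[C@H](CO)Oc2c(OC)cc([C@H]3OC[C@@H](C(=O)c4cc(OC)c(O)c(OC)c4)[C@@H]3CO)cc2OC)ccc1O | target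

**Summary**
Total steps: 21. Longest linear sequence: 18 steps (steps 1, 2, 6–21; the branch through steps 3, 4, 6–21 is equally long).

**Steps most likely to fail, with fallbacks**

Step 6 (three‑component coupling): the lactone enolate may be quenched or undergo retro‑aldol before it is trapped, giving low yields of 12. The fallback decouples the two bond formations. It sets out from 8 (with 5): the lithiated dithiane is added to 5 and the mixture is quenched with NH4Cl at −78 °C, so that the trans Michael lactone F1 is isolated and purified. In a separate operation F1 is deprotonated with LDA in THF at −78 °C, transmetallated with ZnCl2, and the zinc enolate is combined with aldehyde 9 in a directed aldol addition. This comes back to the route at 12.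

Step 8 (acid cyclisation): under protic acid the benzylic cation can also be captured by the electron‑rich Ar′ ring (aryltetralin formation) or by a dithiane sulfur. The fallback avoids acid at the ring‑closing stage. It sets out from 13: TMSBr in CH2Cl2 at 0 °C converts the p‑hydroxybenzylic alcohol into the benzylic bromide F2. Brief shaking with cold aqueous NaHCO3 eliminates HBr to give the quinone methide F3, which is closed by intramolecular 1,6‑addition of the C‑9′ hydroxyl under neutral conditions. This comes back to the route at 14.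

Step 16 (Mitsunobu inversion): the electron‑rich, hindered benzylic carbinol may ionise (loss of stereospecificity) or eliminate. The fallback replaces SN2 inversion by an oxidation–reduction sequence. It sets out from 25: activated MnO2 in CH2Cl2 oxidises the benzylic alcohol to the α‑aryloxy aryl ketone F4. Zn(BH4)2 in Et2O at −30 °C then reduces it under chelation control (zinc bridging the carbonyl and the C‑8″ aryloxy oxygen, hydride delivered anti to the CH2OTBS group) to the anti (erythro) alcohol. This comes back to the route at 27, bypassing 26.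

**Further compounds**
F1 | step 6 | (4R,5R)‑4‑[2‑(4‑benzyloxy‑3,5‑dimethoxyphenyl)‑1,3‑dithian‑2‑yl]‑5‑[(1R,2S,5R)‑menthyloxy]dihydrofuran‑2(3H)‑one | O=C1O[C@@H](O[C@@H]2C[C@H](C)CC[C@H]2C(C)C)[C@H](C2(SCCCS2)c2cc(OC)c(OCc3ccccc3)c(OC)c2)C1
F2 | step 8 | (2R,3R)‑2‑[bromo(4‑hydroxy‑3,5‑dimethoxyphenyl)methyl]‑3‑[2‑(4‑benzyloxy‑3,5‑dimethoxyphenyl)‑1,3‑dithian‑2‑yl]butane‑1,4‑diol (bromide epimers) | COc1cc(C(Br)[C@@H](CO)[C@H](CO)C2(SCCCS2)c2cc(OC)c(OCc3ccccc3)c(OC)c2)cc(OC)c1O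
F3 | step 8 | quinone methide of 13: 4‑alkylidene‑2,6‑dimethoxycyclohexa‑2,5‑dienone with C‑8/C‑8′ as in 13 | COC1=CC(=C[C@@H](CO)[C@H](CO)C2(SCCCS2)c2cc(OC)c(OCc3ccccc3)c(OC)c2)C=C(OC)C1=O
F4 | step 16 | (2S)‑1‑(4‑benzyloxy‑3‑methoxyphenyl)‑3‑(TBSO)‑2‑(aryloxy)propan‑1‑one (aryloxy as in 25) | CC(C)(C)[Si](C)(C)OC[C@H](Oc1c(OC)cc(cc1OC)[C@H]1OC[C@H](C2(SCCCS2)c2cc(OC)c(OCc3ccccc3)c(OC)c2)[C@@H]1CO[Si](C)(C)C(C)(C)C)C(=O)c1ccc(OCc2ccccc2)c(OC)c1
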